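**Plan**
- Retrosynthesis: the acetate and the free acid come from an ethyl 6-oxo-7-en-17-oate. In that enone the C7=C8 bond (aldol condensation) and the C5–C10 bond (Michael addition) are cut together, which opens both rings to an acyclic keto 2-oxo ester. The chain is then cut at C9–C11 (alkylation), C8–C9 (glyoxylate ene reaction) and C3–C4 (conjugate addition to mesityl oxide).
- Forward: the chain is joined C3–C4, then C8–C9, then C9–C11. Ring A (C5–C10) and ring B (C7–C8) then close in one operation, followed by ketone reduction, ester hydrolysis and acetylation.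
- Enabling feature: C6 carries the oxygen and lies between C5 and C7, so as a ketone it makes both carbons nucleophilic. C8 carries the carboxyl carbon C17, so as a 2-oxo ester it is an electrophile and makes C10, reached through C9, a conjugate acceptor. A 1,3-donor pair (C5, C7) thus meets a 1,3-acceptor pair (C10, C8) across the C1–C4 chain.
- Stereochemistry: C10 from a chiral amine catalyst in the ring A closure; C5 and C9 relayed from C10 in the same event; C6 from hydride attack anti to the axial methyl groups; the 12E alkene from the purchased enynol.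

Key step: step 7

Remarks:
- Ring compounds carry labdane numbering (C1–C20; C17 is the carboxyl carbon on C8, C20 the methyl on C10) and CIP descriptors.
- Assumption: the facial preference of the amine catalyst at C10 cannot be derived reliably for this substrate. A first run settles the choice between the quinine- and quinidine-derived pseudo-enantiomers.
- Assumption: 5-bromo-2-methylpent-1-ene and (2E)-3-methylpent-2-en-4-yn-1-ol are taken as purchasable.

Step 1
Reactants: 1 mesityl oxide (4-methylpent-3-en-2-one); 2 5-bromo-2-methylpent-1-ene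
Product: 4 4,4,8-trimethylnon-8-en-2-one, via Grignard reagent 3 (not isolated)
Conditions: Mg, THF, 40 °C; then CuBr·SMe2 (10 mol%), −30 to 0 °C; cold 1 M HCl
Reagents that add atoms: none
Why: Copper-catalysed conjugate addition of a Grignard reagent (Kharasch type) to the β,β-disubstituted enone builds the quaternary C4 and leaves the methyl ketone (C5–C6–C7) and the 1,1-disubstituted alkene (C10) in place; no stereocenter is formed.

Step 2
Reactants: 4 4,4,8-trimethylnon-8-en-2-one; 5 ethyl glyoxylate
Product: 6 ethyl 2-hydroxy-8,8-dimethyl-4-methylidene-10-oxoundecanoate (racemic)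
Conditions: Yb(OTf)3 (10 mol%), CH2Cl2, rt
Reagents that add atoms: none
Why: Lewis-acid-catalysed glyoxylate ene reaction of the 1,1-disubstituted alkene forms C8–C9 at the terminal CH2, the aldehyde being far more reactive than the hindered methyl ketone; the carbinol center is racemic and is removed in step 3, and any trisubstituted-alkene regioisomer converges with 6 at compound 8.

Step 3
Reactants: 6 ethyl 2-hydroxy-8,8-dimethyl-4-methylidene-10-oxoundecanoate
Product: 8 ethyl (3E)-4,8,8-trimethyl-2,10-dioxoundec-3-enoate, via deconjugated keto ester 7 (not isolated)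
Conditions: Dess–Martin periodinane, CH2Cl2, rt; then Et3N (0.2 equiv), rt
Reagents that add atoms: none
Why: Dess–Martin oxidation of the α-hydroxy ester gives the 2-oxo ester, whose C9–H2 is acidic enough for triethylamine to move the double bond into conjugation, the E isomer (keto group cis to the methyl) being the expected thermodynamic one.

Step 4
Reactants: 9 (2E)-3-methylpent-2-en-4-yn-1-ol
Product: 10 (2E)-3-methylpenta-2,4-dien-1-ol
Conditions: H2 (1 atm), Pd/CaCO3 poisoned with Pb(OAc)2, quinoline, EtOAc, rt
Reagents that add atoms: none
Why: Lindlar semi-hydrogenation reduces the terminal alkyne to the vinyl group and leaves the trisubstituted alkene untouched, so the purchased E geometry is kept.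

Step 5
Reactants: 10 (2E)-3-methylpenta-2,4-dien-1-ol
Product: 11 (3E)-5-bromo-3-methylpenta-1,3-diene
Conditions: PBr3 (0.4 equiv), Et2O, −20 °C; used at once
Reagents that add atoms: phosphorus tribromide, BrP(Br)Br
Why: Bromination of the primary allylic alcohol with PBr3 (SN2) should give the conjugated primary bromide with the E geometry retained.

Step 6
Reactants: 8 ethyl (3E)-4,8,8-trimethyl-2,10-dioxoundec-3-enoate; 11 (3E)-5-bromo-3-methylpenta-1,3-diene
Product: 12 ethyl 8,8-dimethyl-4-methylidene-3-[(2E)-3-methylpenta-2,4-dien-1-yl]-2,10-dioxoundecanoate (racemic at C3)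
Conditions: KOtBu (1.0 equiv), THF, −78 °C; then 11, −78 to −30 °C
Reagents that add atoms: none
Why: Deconjugative α-alkylation of an enone through its potassium dienolate: reversible deprotonation by KOtBu selects the vinylogous methyl of the 2-oxo-enoate over the much less acidic methyl ketone, and the dienolate should react with the allylic bromide at its α-carbon (C9); the new C9 center is racemic and labile and is reset in step 7, as is the position of the double bond.

Step 7
Reactants: 12 ethyl 8,8-dimethyl-4-methylidene-3-[(2E)-3-methylpenta-2,4-dien-1-yl]-2,10-dioxoundecanoate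
Product: 16 ethyl (5R,9S,10S)-6-oxolabda-7,12E,14-trien-17-oate, via conjugated enone 13 (not isolated), via Michael adduct 14 (not isolated), via aldol 15 (not isolated)
Conditions: 9-amino-9-deoxy-epi-quinine or 9-amino-9-deoxy-epi-quinidine (20 mol%; pseudo-enantiomer chosen for the 10S configuration of 16), CF3CO2H (40 mol%), toluene (0.05 M), 40 °C; filtered through silica and used at once
Reagents that add atoms: none
Why: Proposed new method: the amine salt first moves the exocyclic double bond of 12 into conjugation (13; C9–H is α to the 2-oxo ester) and condenses reversibly with the C6 ketone, whose C5=C6 enamine adds to C10 of the enone while the protonated quinuclidine holds the 1,2-dicarbonyl by a hydrogen bond (14); the C6 iminium then tautomerises to the C6=C7 enamine, which adds to the C8 keto group (15) and loses water to the C7=C8 enone, and hydrolysis frees the catalyst. The closest known reaction types are the amine-catalysed formal [3+3] Michael/aldol annulation of the α and α′ carbons of a ketone with a β,γ-unsaturated α-keto ester and the cinchona primary-amine-catalysed Michael additions that create quaternary carbons at β,β-disubstituted enones; the intramolecular double ring closure onto a fully substituted acceptor is the part without precedent. Ring A closes by a 6-(enolexo)-exo-trig Michael addition and ring B by a 6-(enolendo)-exo-trig aldol addition followed by dehydration. C10 is set by the catalyst, which should block one face of the acceptor in a chair-like transition state; C5, which stays enolisable, should settle with H-5 anti to the C10 methyl (trans ring fusion), and C9, which equilibrates in the open 2-oxo ester, should enter the chair of ring B with its side chain equatorial (cis to the C10 methyl). The step needs attack by C5 and not by C7: only the C5 enamine reaches C10 through a six-membered transition state, whereas the C7 enamine would need an eight-membered one and returns to the ketone, so the reversible enamine pool should drain through C5.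

Step 8
Reactants: 16 ethyl (5R,9S,10S)-6-oxolabda-7,12E,14-trien-17-oate
Product: 17 ethyl (5R,6S,9S,10S)-6-hydroxylabda-7,12E,14-trien-17-oate
Conditions: NaBH4, CeCl3·7H2O, MeOH, −40 °C
Reagents that add atoms: none
Why: Luche reduction: CeCl3 directs 1,2-attack on the enone carbonyl and hydride should arrive from the face opposite the axial methyl groups on C10 and C4, which places the new hydroxyl cis to the C10 methyl (6S); the ester and the diene are not reduced.

Step 9
Reactants: 17 ethyl (5R,6S,9S,10S)-6-hydroxylabda-7,12E,14-trien-17-oate
Product: 18 (5R,6S,9S,10S)-6-hydroxylabda-7,12E,14-trien-17-oic acid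
Conditions: LiOH·H2O, THF/H2O, 45 °C; then 1 M HCl to pH 3, 0 °C
Reagents that add atoms: lithium hydroxide, [Li+].[OH-]
Why: Saponification of the ethyl ester; C9–H is no longer activated by a ketone and the C6 hydroxyl is trans to the carboxyl across C7=C8, so neither epimerisation nor lactonisation is expected.

Step 10
Reactants: 18 (5R,6S,9S,10S)-6-hydroxylabda-7,12E,14-trien-17-oic acid
Product: 20 (5R,6S,9S,10S)-6-acetoxylabda-7,12E,14-trien-17-oic acid (CNP0294871.1), via mixed anhydride 19 (not isolated)
Conditions: Ac2O, pyridine, DMAP (cat.), CH2Cl2, rt; then H2O/THF, rt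
Reagents that add atoms: acetic anhydride, CC(=O)OC(C)=O
Why: DMAP-catalysed acetylation of the hindered axial allylic alcohol; the carboxyl group is converted to the mixed anhydride at the same time, and water cleaves it back at the less hindered acetyl carbonyl.

**Compound list**
1 | mesityl oxide (4-methylpent-3-en-2-one) | CC(C)=CC(C)=O | starting material
2 | 5-bromo-2-methylpent-1-ene | C=C(C)CCCBr | starting material
3 | (4-methylpent-4-en-1-yl)magnesium bromide | C=C(C)CCC[Mg]Br | intermediate
4 | 4,4,8-trimethylnon-8-en-2-one | CC(=O)CC(C)(C)CCCC(C)=C | intermediate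
5 | ethyl glyoxylate | CCOC(=O)C=O | starting material
6 | ethyl 2-hydroxy-8,8-dimethyl-4-methylidene-10-oxoundecanoate (racemic) | CCOC(=O)C(O)CC(=C)CCCC(C)(C)CC(C)=O | intermediate
7 | ethyl 8,8-dimethyl-4-methylidene-2,10-dioxoundecanoate | CCOC(=O)C(=O)CC(=C)CCCC(C)(C)CC(C)=O | intermediate
8 | ethyl (3E)-4,8,8-trimethyl-2,10-dioxoundec-3-enoate | CCOC(=O)C(=O)/C=C(\C)CCCC(C)(C)CC(C)=O | intermediate
9 | (2E)-3-methylpent-2-en-4-yn-1-ol | OC/C=C(C)/C#C | starting material
10 | (2E)-3-methylpenta-2,4-dien-1-ol | OC/C=C(C)/C=C | intermediate
11 | (3E)-5-bromo-3-methylpenta-1,3-diene | BrC/C=C(C)/C=C | intermediate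
12 | ethyl 8,8-dimethyl-4-methylidene-3-[(2E)-3-methylpenta-2,4-dien-1-yl]-2,10-dioxoundecanoate (racemic at C3) | CCOC(=O)C(=O)C(C/C=C(C)/C=C)C(=C)CCCC(C)(C)CC(C)=O | intermediate
13 | ethyl 4,8,8-trimethyl-3-[(2E)-3-methylpenta-2,4-dien-1-yl]-2,10-dioxoundec-3-enoate (either geometry at C3=C4) | CCOC(=O)C(=O)C(C/C=C(C)/C=C)=C(C)CCCC(C)(C)CC(C)=O | intermediate
14 | ethyl (5E)-3-[(1S,2R)-2-acetyl-1,3,3-trimethylcyclohexyl]-6-methyl-2-oxoocta-5,7-dienoate (C3 not fixed) | C=C/C(C)=C/CC(C(=O)C(=O)OCC)[C@]1(C)CCCC(C)(C)[C@H]1C(C)=O | intermediate
15 | ethyl (5R,9S,10S)-8-hydroxy-6-oxolabda-12E,14-dien-17-oate (C8 not fixed) | C=C/C(C)=C/C[C@@H]1C(O)(C(=O)OCC)CC(=O)[C@@H]2C(C)(C)CCC[C@@]12C | intermediate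
16 | ethyl (5R,9S,10S)-6-oxolabda-7,12E,14-trien-17-oate | C=C/C(C)=C/C[C@@H]1C(C(=O)OCC)=CC(=O)[C@@H]2C(C)(C)CCC[C@@]12C | intermediate
17 | ethyl (5R,6S,9S,10S)-6-hydroxylabda-7,12E,14-trien-17-oate | C=C/C(C)=C/C[C@@H]1C(C(=O)OCC)=C[C@H](O)[C@@H]2C(C)(C)CCC[C@@]12C | intermediate
18 | (5R,6S,9S,10S)-6-hydroxylabda-7,12E,14-trien-17-oic acid | C=C/C(C)=C/C[C@@H]1C(C(=O)O)=C[C@H](O)[C@@H]2C(C)(C)CCC[C@@]12C | intermediate
19 | acetic (5R,6S,9S,10S)-6-acetoxylabda-7,12E,14-trien-17-oic anhydride | C=C/C(C)=C/C[C@@H]1C(C(=O)OC(C)=O)=C[C@H](OC(C)=O)[C@@H]2C(C)(C)CCC[C@@]12C | intermediate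
20 | (5R,6S,9S,10S)-6-acetoxylabda-7,12E,14-trien-17-oic acid (CNP0294871.1) | C=C/C(C)=C/C[C@@H]1C(C(=O)O)=C[C@H](OC(C)=O)[C@@H]2C(C)(C)CCC[C@@]12C | target

Total step count: 10. Longest linear sequence: 8 steps (steps 1, 2, 3, 6, 7, 8, 9, 10).

**Steps most likely to fail**

Step 7 (Proposed new method). The catalyst may not tell apart the two faces of the fully substituted C10, the Michael addition may revert before ring B closes, and C9 of 16, which is γ to the C6 ketone, may epimerise on long exposure to the amine salt. The fallback uses known chemistry and sets out from 12. Compound 12 is cyclised with an achiral amine salt (pyrrolidine/AcOH, toluene, 60 °C; an amine-catalysed Michael/aldol condensation of the Robinson type). This should give 16 as the racemate, that is, together with its enantiomer ethyl (5S,9R,10R)-6-oxolabda-7,12E,14-trien-17-oate F1. Luche reduction and saponification as in steps 8 and 9 then give 17 and 18 together with their enantiomers ethyl (5S,6R,9R,10R)-6-hydroxylabda-7,12E,14-trien-17-oate F2 and (5S,6R,9R,10R)-6-hydroxylabda-7,12E,14-trien-17-oic acid F3. The racemic acid is resolved by crystallisation with 1-phenylethylamine, the enantiomer that gives the less soluble salt with 18 being chosen by trial: the 1-phenylethylammonium salt of 18 F4 is separated from the 1-phenylethylammonium salt of the enantiomeric acid F5. Acidification of F4 returns 18, where the route is rejoined.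

Step 6. The 2-oxo ester dienolate may be alkylated on oxygen or twice, or may condense with itself. The fallback replaces the enolate SN2 reaction by a palladium π-allyl alkylation and sets out from 10 and 8. Dienol 10 is converted with methyl chloroformate and pyridine into methyl (2E)-3-methylpenta-2,4-dien-1-yl carbonate F6. F6 and 8 are then treated with Pd(PPh3)4 (5 mol%) in THF at rt. Zerovalent palladium ionises the carbonate, the methoxide set free deprotonates 8, and the soft dienolate attacks a terminal carbon of the pentadienyl–palladium complex; both termini give the same constitution. Any O-allyl product is re-ionised, so the C-alkylated compound should accumulate. This returns to the route at 12.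

Step 9. Hydrolysis of the hindered conjugated ester may be slow, and prolonged heating in base may shift the C7=C8 double bond or degrade the diene. The fallback reaches the acid by reduction and re-oxidation and sets out from 17. Compound 17 is reduced with iBu2AlH (CH2Cl2, −78 °C) to (5R,6S,9S,10S)-labda-7,12E,14-triene-6,17-diol F7. The primary allylic alcohol is oxidised selectively with TEMPO/PhI(OAc)2 to (5R,6S,9S,10S)-6-hydroxylabda-7,12E,14-trien-17-al F8, the hindered secondary alcohol being left alone. Pinnick oxidation (NaClO2, NaH2PO4, 2-methyl-2-butene, tBuOH/H2O) then gives 18, where the route is rejoined.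

**Further compounds**
F1 | step 7 | ethyl (5S,9R,10R)-6-oxolabda-7,12E,14-trien-17-oate | C=C/C(C)=C/C[C@H]1C(C(=O)OCC)=CC(=O)[C@H]2C(C)(C)CCC[C@]12C
F2 | step 7 | ethyl (5S,6R,9R,10R)-6-hydroxylabda-7,12E,14-trien-17-oate | C=C/C(C)=C/C[C@H]1C(C(=O)OCC)=C[C@@H](O)[C@H]2C(C)(C)CCC[C@]12C
F3 | step 7 | (5S,6R,9R,10R)-6-hydroxylabda-7,12E,14-trien-17-oic acid | C=C/C(C)=C/C[C@H]1C(C(=O)O)=C[C@@H](O)[C@H]2C(C)(C)CCC[C@]12C
F4 | step 7 | 1-phenylethylammonium (5R,6S,9S,10S)-6-hydroxylabda-7,12E,14-trien-17-oate (amine stereochemistry not shown here or in F5) | C=C/C(C)=C/C[C@@H]1C(C(=O)[O-])=C[C@H](O)[C@@H]2C(C)(C)CCC[C@@]12C.CC([NH3+])c1ccccc1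
F5 | step 7 | 1-phenylethylammonium (5S,6R,9R,10R)-6-hydroxylabda-7,12E,14-trien-17-oate | C=C/C(C)=C/C[C@H]1C(C(=O)[O-])=C[C@@H](O)[C@H]2C(C)(C)CCC[C@]12C.CC([NH3+])c1ccccc1
F6 | step 6 | methyl (2E)-3-methylpenta-2,4-dien-1-yl carbonate | COC(=O)OC/C=C(C)/C=C
F7 | step 9 | (5R,6S,9S,10S)-labda-7,12E,14-triene-6,17-diol | C=C/C(C)=C/C[C@@H]1C(CO)=C[C@H](O)[C@@H]2C(C)(C)CCC[C@@]12C
F8 | step 9 | (5R,6S,9S,10S)-6-hydroxylabda-7,12E,14-trien-17-al | C=C/C(C)=C/C[C@@H]1C(C=O)=C[C@H](O)[C@@H]2C(C)(C)CCC[C@@]12C
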